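The data were computed from invented constants, noise included.

The chemist at the bench must charge violet or green next, and we want to choose before either flask is spent.

| flask | starting material | partner | temperature | remark | time |
|---|---|---|---|---|---|
| gamma | 0.050 M (fed, over 4.0 h) | 6 equiv | 5 °C | run made earlier |  |
| zeta | 0.050 M (fed, over 4.0 h) | 8 equiv | 5 °C | run made earlier |  |
| violet | 0.050 M (fed, over 4.0 h) | 4.00 equiv |  | at 5 °C until 4.0 h, from then on at 30 °C | 20 h |
| green | 0.012 M (fed, over 4.0 h) | 4.00 equiv |  | at 5 °C throughout | 20 h |

| run | time / h | target / % | side product A / % | side product B / % |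
|---|---|---|---|---|
| gamma | 3.00 | 34.2 | 10.4 | 2.3 |
| gamma | 6.00 | 66.0 | 20.9 | 5.5 |
| gamma | 10.0 | 70.2 | 22.7 | 6.4 |
| gamma | 12.0 | 70.6 | 23.5 | 6.6 |
| zeta | 3.00 | 41.0 | 9.6 | 1.7 |
| zeta | 6.00 | 74.2 | 18.5 | 4.5 |
| zeta | 10.0 | 76.9 | 18.5 | 4.9 |
| zeta | 12.0 | 77.5 | 18.6 | 4.5 |

(scatter of a reading: 0.5 percentage points)

- the winner by share of target in all that became target or side product A or side product B; "neither" if no more than 2 percentage points parts them (violet / green / neither)
- share of target in all that became target or side product A or side product B, violet
- share of target in all that became target or side product A or side product B, green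

At 12.0 h, target over side product A rises with partner, so we divide that reading by the charged [partner]. Gamma gives 10.0 L mol⁻¹ and zeta gives 10.4 L mol⁻¹. Their mean, a reading with the scatter of its data, is 10.2 L mol⁻¹: the selectivity factor s, target formed per side product A for each mole per litre of partner. Side product B we treat as a small correction, taking gamma's fraction of reacted material, 6.55 %. Our reckoning for each flask is then:

x = s[partner], share = (1 − b) · x/(1 + x)

green: [partner] = 0.0480 M, x = 0.490, share = 30.7 %

violet, as if held at 5 °C: [partner] = 0.200 M, x = 2.04, share = 62.7 %

The earlier runs do not show what 30 °C does to violet. But green's share is half of violet's, so warming must cost violet that much before the order changes. We charge violet.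

The forecast also picks violet, with 57 % for violet and 32 % for green. It puts violet at about 60 % before warming, notes “About 38% of the material reacts after warming” and shades that figure down to its 57 %. Our unwarmed 62.7 % is higher than either figure.

Violet gives 49.7 % and green 30.3 %, so the winner is violet.

    starting material + partner → target (k = 2.20 L mol⁻¹ h⁻¹, Ea = 55.0 kJ mol⁻¹)
    starting material → side product A (k = 0.190 h⁻¹, Ea = 93.0 kJ mol⁻¹)
    2 starting material → side product B (k = 2.50 L mol⁻¹ h⁻¹, Ea = 52.0 kJ mol⁻¹)
    partner → decomposed reagent (k = 0.0200 h⁻¹, Ea = 92.0 kJ mol⁻¹)
    (constants at 5 °C)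

At 4.00 h, violet's target over side product A was 2.09, beside our x of 2.04. By 20.0 h, the warm stage had added 0.456 target per side product A.

For a neighbour of green charged with 1.60 equiv of partner, x = 0.196, so the share comes to 15.3 %. The computed flask gives 14.5 %.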